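## Retrosynthetic overview

1. The target comes from a bicyclic tert-butyl 3,19-dihydroxylabda-7,13E-dienoate with an equatorial 3-OH. The late steps are ester cleavage, O-acetylation, oxidation of C-19 to the aldehyde, and inversion at C-3 by oxidation followed by 19-OH-directed reduction.
2. The bicyclic diol comes from one acyclic C20 chain, the (14R,15S)-cis-epoxy alcohol of 16-hydroxygeranylgeranoate, by a single head-to-tail cation-olefin cascade. Ring A closes first (C4-C5) and ring B second (C9-C10). Loss of H-7 ends the cascade, and the enoate is the built-in stop.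
3. The epoxy alcohol comes from the (14Z)-allylic alcohol by Sharpless epoxidation. The Z geometry becomes the axial C-19, and the C-14 oxirane carbon fixes the absolute sense of folding.
4. The Z-allylic alcohol comes from the C17 trisnor aldehyde (beta-oxido-ylide Wittig plus CH2O). That aldehyde comes from tert-butyl geranylgeranoate (terminal oxirane, then periodic acid), which comes from farnesylacetone and a phosphonoacetate (HWE).

Assumption: (5E,9E)-farnesylacetone is bought isomerically pure. Acyclic compounds are numbered from the ester carbon. Bicyclic compounds use labdane numbering, with C-19 as the axial C-4 substituent cis to C-20.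

## Route

Step 1
Reactants: 1 (5E,9E)-farnesylacetone; 2 tert-butyl diethylphosphonoacetate
Product: 3 tert-butyl (2E,6E,10E)-3,7,11,15-tetramethylhexadeca-2,6,10,14-tetraenoate (tert-butyl geranylgeranoate)
Conditions: NaH, THF, 0 °C to rt
Reagents that add atoms: tert-butyl diethylphosphonoacetate (2), CCOP(=O)(CC(=O)OC(C)(C)C)OCC
Why: Horner-Wadsworth-Emmons olefination of the methyl ketone favours the (2E)-enoate (about 5:1, the 2Z isomer is removed on silica), and the bulky tert-butyl ester is chosen because it later has to tolerate butyllithium, methanolic carbonate and hydride reagents.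

Step 2
Reactants: 3 tert-butyl geranylgeranoate
Product: 5 racemic tert-butyl (2E,6E,10E)-14,15-epoxy-3,7,11,15-tetramethylhexadeca-2,6,10-trienoate, via bromohydrin 4 (not isolated)
Conditions: NBS, THF/H2O, 0 °C; then K2CO3, MeOH, rt
Reagents that add atoms: water, O; N-bromosuccinimide, O=C1CCC(=O)N1Br (its bromine stays only in 4)
Why: In this van Tamelen terminal bromohydrin formation the coiled polyene exposes only the electron-rich 14,15-alkene to NBS in aqueous THF (the enoate alkene is inert), and carbonate then closes 4 by intramolecular Williamson displacement to an oxirane whose racemic stereocentre is erased in step 3.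

Step 3
Reactants: 5 racemic terminal epoxide
Product: 6 tert-butyl (2E,6E,10E)-3,7,11-trimethyl-14-oxotetradeca-2,6,10-trienoate
Conditions: H5IO6, THF/Et2O, 0 °C
Reagents that add atoms: none
Why: Periodic acid hydrolyses the trisubstituted oxirane in situ and cleaves the glycol (Malaprade cleavage), leaving the three remaining alkenes and the tert-butyl ester untouched.

Step 4
Reactants: 6 trisnor aldehyde; 7 ethyltriphenylphosphonium bromide; 8 paraformaldehyde
Product: 11 tert-butyl (2E,6E,10E,14Z)-16-hydroxy-3,7,11,15-tetramethylhexadeca-2,6,10,14-tetraenoate, via betaine 9 (not isolated), via beta-oxido ylide 10 (not isolated)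
Conditions: 7, n-BuLi, THF, 0 °C; 6, −78 °C; n-BuLi (1.0 equiv), −78 to 0 °C; 8, 0 °C to rt; H2O
Reagents that add atoms: ethyltriphenylphosphonium bromide (7), CC[P+](c1ccccc1)(c1ccccc1)c1ccccc1.[Br-]; paraformaldehyde (8), C=O
Why: In this Corey-Yamamoto/Schlosser beta-oxido-ylide variant of the Wittig reaction, lithiobetaine 9 is deprotonated faster than butyllithium attacks the hindered enoate at −78 °C, ylide 10 captures formaldehyde, and loss of Ph3PO through the oxygen of the original aldehyde gives the trisubstituted alkene with chain and CH2OH cis (14Z, typically above 95:5).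

Step 5
Reactants: 11 (14Z)-allylic alcohol
Product: 12 tert-butyl (2E,6E,10E,14R,15S)-14,15-epoxy-16-hydroxy-3,7,11,15-tetramethylhexadeca-2,6,10-trienoate (cis-oxirane, chain and CH2OH on the same side)
Conditions: Ti(OiPr)4 (10 mol %), L-(+)-diethyl tartrate (12 mol %), t-BuOOH, 4 Å sieves, CH2Cl2, −20 °C
Reagents that add atoms: tert-butyl hydroperoxide, CC(C)(C)OO
Why: Katsuki-Sharpless asymmetric epoxidation touches only the allylic-alcohol alkene, and L-(+)-tartrate delivers oxygen to the face that gives the (2S,3R)-type cis-epoxy alcohol, here (15S,14R), in about 90% ee for a Z-2-methylalkenol (raised later by crystallising 14).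

Step 6
Reactants: 12 (14R,15S)-epoxy alcohol
Product: 14 tert-butyl (3R,4R,5S,9R,10S)-3,19-dihydroxylabda-7,13E-dien-15-oate (3-OH equatorial; 19-CH2OH axial; trans-decalin), via dichloroaluminium alkoxide 13 (not isolated)
Conditions: MeAlCl2 (3 equiv), CH2Cl2, −78 °C; 1 M HCl quench
Reagents that add atoms: MeAlCl2, C[Al](Cl)Cl (aluminium and chlorine stay only in 13)
Why: Proposed new method: this is an epoxide-initiated cation-olefin bicyclization run on the unprotected 2,3-epoxy alcohol, closest to the known MeAlCl2-promoted epoxy-polyene cyclizations and to hydroxyl-delivered Lewis-acid openings of 2,3-epoxy alcohols, in which the first equivalent of MeAlCl2 forms alkoxide 13 whose aluminium chelates the oxirane oxygen and ionises the tertiary C15-O bond, the 10,11-alkene attacks C-15 from the rear (inversion) through a chair-chair fold so that the retained C14-O bond becomes the equatorial 3-OH, the Z-CH2O arm becomes axial C-19 and the E-alkenes give the trans-decalin with an equatorial C-9 side chain, the aluminium-complexed enoate is too electron-poor to add, the C-8 cation loses axial H-7 (scavenged as methane, so no acid isomerises the 7-ene), and the six-membered O3-Al-O19 chelate holds the aluminium-bridged O-19 anti to C-5, away from the C-10 cation and poorly disposed to push a C-16 hydride shift.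

Step 7
Reactants: 14 3,19-diol (3-OH equatorial)
Product: 15 tert-butyl (4R,5S,9R,10S)-3,19-dioxolabda-7,13E-dien-15-oate
Conditions: Dess-Martin periodinane (2.5 equiv), CH2Cl2, 0 °C to rt; filtration through silica
Reagents that add atoms: none
Why: Dess-Martin oxidation converts both carbinols under neutral non-aqueous conditions, which protects the non-enolisable 1,3-keto aldehyde from base-induced deformylation, and no stereocentre is touched because C-4 is quaternary.

Step 8
Reactants: 15 keto aldehyde
Product: 17 tert-butyl (3S,4R,5S,9R,10S)-3,19-dihydroxylabda-7,13E-dien-15-oate (3-OH axial), via 19-hydroxy-3-ketone 16 (not isolated)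
Conditions: Me4NBH(OAc)3 (5 equiv), MeCN/AcOH, −20 °C to rt
Reagents that add atoms: none
Why: In this Saksena-Evans hydroxyl-directed reduction, triacetoxyborohydride reduces the aldehyde but not an isolated ketone, the axial 19-oxygen of 16 then binds boron and passes its hydride to C-3 through a six-membered chair from the C-19 face, and the new hydroxyl therefore ends on the opposite face, axial and (3S).

Step 9
Reactants: 17 3,19-diol (3-OH axial)
Product: 19 tert-butyl (3S,4S,5S,9R,10S)-3-acetoxy-19-oxolabda-7,13E-dien-15-oate, via 3-hydroxy-19-aldehyde 18 (not isolated)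
Conditions: TEMPO (10 mol %), PhI(OAc)2, CH2Cl2, rt; then Ac2O, pyridine, DMAP, rt
Reagents that add atoms: acetic anhydride, CC(=O)OC(C)=O
Why: Oxoammonium (TEMPO/PhI(OAc)2) oxidation selects the primary alcohol over the hindered axial secondary one, the trans-diaxial 18 can neither lactolise nor eliminate (no alpha-hydrogen), and DMAP-catalysed acyl transfer in the same flask acetylates 3-OH with retention.

Step 10
Reactants: 19 acetoxy aldehyde tert-butyl ester
Product: 21 (3S,4S,5S,9R,10S)-3-acetoxy-19-oxolabda-7,13E-dien-15-oic acid (CNP0312710.1), via trimethylsilyl ester 20 (not isolated)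
Conditions: Me3SiOTf, 2,6-lutidine, CH2Cl2, 0 °C; then H2O (pH 5)
Reagents that add atoms: Me3SiOTf, C[Si](C)(C)OS(=O)(=O)C(F)(F)F (its silyl group stays only in 20)
Why: Silyl-triflate-mediated tert-butyl ester cleavage (E1 loss of isobutene from the O-silylated ester, buffered by lutidine) avoids free Brønsted acid, so the 7-ene, the acetate and the non-enolisable aldehyde survive, and water then hydrolyses silyl ester 20.

## Compound list

1 | (5E,9E)-farnesylacetone, (5E,9E)-6,10,14-trimethylpentadeca-5,9,13-trien-2-one | CC(C)=CCC/C(C)=C/CC/C(C)=C/CCC(C)=O | starting material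
2 | tert-butyl diethylphosphonoacetate | CCOP(=O)(CC(=O)OC(C)(C)C)OCC | starting material
3 | tert-butyl (2E,6E,10E)-geranylgeranoate | CC(C)=CCC/C(C)=C/CC/C(C)=C/CC/C(C)=C/C(=O)OC(C)(C)C | intermediate
4 | tert-butyl (2E,6E,10E)-14-bromo-15-hydroxy-3,7,11,15-tetramethylhexadeca-2,6,10-trienoate (racemic) | CC(C)(O)C(Br)CC/C(C)=C/CC/C(C)=C/CC/C(C)=C/C(=O)OC(C)(C)C | intermediate
5 | tert-butyl (2E,6E,10E)-14,15-epoxy-3,7,11,15-tetramethylhexadeca-2,6,10-trienoate (racemic) | CC1(C)OC1CC/C(C)=C/CC/C(C)=C/CC/C(C)=C/C(=O)OC(C)(C)C | intermediate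
6 | tert-butyl (2E,6E,10E)-3,7,11-trimethyl-14-oxotetradeca-2,6,10-trienoate | O=CCC/C(C)=C/CC/C(C)=C/CC/C(C)=C/C(=O)OC(C)(C)C | intermediate
7 | ethyltriphenylphosphonium bromide | CC[P+](c1ccccc1)(c1ccccc1)c1ccccc1.[Br-] | starting material
8 | paraformaldehyde (source of CH2O) | C=O | starting material
9 | betaine from 6 and the ethylidene ylide (drawn as the zwitterion, new centres unassigned) | CC(C([O-])CC/C(C)=C/CC/C(C)=C/CC/C(C)=C/C(=O)OC(C)(C)C)[P+](c1ccccc1)(c1ccccc1)c1ccccc1 | intermediate
10 | lithium beta-oxido ylide | CC(=P(c1ccccc1)(c1ccccc1)c1ccccc1)C([O-])CC/C(C)=C/CC/C(C)=C/CC/C(C)=C/C(=O)OC(C)(C)C.[Li+] | intermediate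
11 | tert-butyl (2E,6E,10E,14Z)-16-hydroxy-3,7,11,15-tetramethylhexadeca-2,6,10,14-tetraenoate | OC/C(C)=C\CC/C(C)=C/CC/C(C)=C/CC/C(C)=C/C(=O)OC(C)(C)C | intermediate
12 | tert-butyl (2E,6E,10E,14R,15S)-14,15-epoxy-16-hydroxy-3,7,11,15-tetramethylhexadeca-2,6,10-trienoate | OC[C@]1(C)O[C@@H]1CC/C(C)=C/CC/C(C)=C/CC/C(C)=C/C(=O)OC(C)(C)C | intermediate
13 | O-16 dichloroaluminium alkoxide of 12 | Cl[Al](Cl)OC[C@]1(C)O[C@@H]1CC/C(C)=C/CC/C(C)=C/CC/C(C)=C/C(=O)OC(C)(C)C | intermediate
14 | tert-butyl (3R,4R,5S,9R,10S)-3,19-dihydroxylabda-7,13E-dien-15-oate (3-OH equatorial) | O[C@@H]1CC[C@@]2(C)[C@H](CC/C(C)=C/C(=O)OC(C)(C)C)C(C)=CC[C@@H]2[C@]1(C)CO | intermediate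
15 | tert-butyl (4R,5S,9R,10S)-3,19-dioxolabda-7,13E-dien-15-oate | O=C1CC[C@@]2(C)[C@H](CC/C(C)=C/C(=O)OC(C)(C)C)C(C)=CC[C@@H]2[C@]1(C)C=O | intermediate
16 | tert-butyl (4R,5S,9R,10S)-19-hydroxy-3-oxolabda-7,13E-dien-15-oate | O=C1CC[C@@]2(C)[C@H](CC/C(C)=C/C(=O)OC(C)(C)C)C(C)=CC[C@@H]2[C@]1(C)CO | intermediate
17 | tert-butyl (3S,4R,5S,9R,10S)-3,19-dihydroxylabda-7,13E-dien-15-oate (3-OH axial) | O[C@H]1CC[C@@]2(C)[C@H](CC/C(C)=C/C(=O)OC(C)(C)C)C(C)=CC[C@@H]2[C@]1(C)CO | intermediate
18 | tert-butyl (3S,4S,5S,9R,10S)-3-hydroxy-19-oxolabda-7,13E-dien-15-oate | O[C@H]1CC[C@@]2(C)[C@H](CC/C(C)=C/C(=O)OC(C)(C)C)C(C)=CC[C@@H]2[C@]1(C)C=O | intermediate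
19 | tert-butyl (3S,4S,5S,9R,10S)-3-acetoxy-19-oxolabda-7,13E-dien-15-oate | CC(=O)O[C@H]1CC[C@@]2(C)[C@H](CC/C(C)=C/C(=O)OC(C)(C)C)C(C)=CC[C@@H]2[C@]1(C)C=O | intermediate
20 | trimethylsilyl (3S,4S,5S,9R,10S)-3-acetoxy-19-oxolabda-7,13E-dien-15-oate | CC(=O)O[C@H]1CC[C@@]2(C)[C@H](CC/C(C)=C/C(=O)O[Si](C)(C)C)C(C)=CC[C@@H]2[C@]1(C)C=O | intermediate
21 | (3S,4S,5S,9R,10S)-3-acetoxy-19-oxolabda-7,13E-dien-15-oic acid (CNP0312710.1) | CC(=O)O[C@H]1CC[C@@]2(C)[C@H](CC/C(C)=C/C(=O)O)C(C)=CC[C@@H]2[C@]1(C)C=O | target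

## Step count and risks

Total step count: 10. Longest linear sequence: 10 (from 1).

**Step 6 (bicyclization of the free epoxy alcohol).** There are five ways it could fail:
- a 1,2-hydride shift from C-16 to C-15, giving an acyclic aldol-type aldehyde;
- capture of the C-10 cation by O-19;
- a stall at the monocyclic stage;
- formation of 8(17)- or 8(9)-ene isomers, which are separable on AgNO3-silica;
- a third ring closure onto the enoate.

The fallback replaces hydroxyl-delivered activation with an O-blocked substrate and an external Lewis acid. It sets out from 12 and comes back at 14. Compound 12 is silylated (t-BuPh2SiCl, imidazole, DMF) to the tert-butyldiphenylsilyl ether F1. The bulky, weakly basic siloxy group of this ether neither chelates nor traps cations. SnCl4 in CH2Cl2 at −78 °C cyclises it to the 19-O-silyl bicyclic alcohol F2, and Bu4NF in THF then frees 14.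

**Step 4 (beta-oxido ylide next to an enoate).** Butyllithium or the basic ylide may attack or gamma-deprotonate the ester, which would erode the yield or the 2E geometry. The fallback sets out from 6 and comes back at 11, and it uses a stabilised phosphonate instead of a lithiated betaine. Compound 6 is olefinated under Still-Gennari conditions (methyl 2-[bis(2,2,2-trifluoroethoxy)phosphoryl]propanoate, KN(SiMe3)2, 18-crown-6, THF, −78 °C) to the (14Z)-methyl tert-butyl diester F3. Only the methyl ester of this diester is reduced by i-Bu2AlH (2.1 equiv, CH2Cl2, −78 °C), which gives 11.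

**Step 8 (double reduction with directed delivery to C-3).** The hindered neopentyl aldehyde may be reduced slowly, 15 may deformylate, or the delivery to the flanked ketone may stall. The fallback sets out from 14 and comes back at 19. It never makes the keto aldehyde, and it relies on steric approach control instead of directed delivery. The sequence is:
- Compound 14 is silylated at the primary hydroxyl (t-BuMe2SiCl, imidazole) to the 19-O-tert-butyldimethylsilyl ether F4.
- Dess-Martin oxidation gives the 3-ketone F5.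
- LiBH(s-Bu)3 at −78 °C attacks from the equatorial side, and the alkoxide is acetylated in the flask (Ac2O, DMAP) to the axial 3-acetate F6.
- HF·pyridine gives the 3-acetoxy-19-alcohol F7.
- Dess-Martin oxidation gives 19.

## Further compounds

F1 | step 6 | tert-butyl (2E,6E,10E,14R,15S)-16-(tert-butyldiphenylsilyloxy)-14,15-epoxy-3,7,11,15-tetramethylhexadeca-2,6,10-trienoate | CC(C)(C)[Si](OC[C@]1(C)O[C@@H]1CC/C(C)=C/CC/C(C)=C/CC/C(C)=C/C(=O)OC(C)(C)C)(c1ccccc1)c1ccccc1
F2 | step 6 | tert-butyl (3R,4R,5S,9R,10S)-19-(tert-butyldiphenylsilyloxy)-3-hydroxylabda-7,13E-dien-15-oate | O[C@@H]1CC[C@@]2(C)[C@H](CC/C(C)=C/C(=O)OC(C)(C)C)C(C)=CC[C@@H]2[C@]1(C)CO[Si](c1ccccc1)(c1ccccc1)C(C)(C)C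
F3 | step 4 | 1-tert-butyl 16-methyl (2E,6E,10E,14Z)-3,7,11,15-tetramethylhexadeca-2,6,10,14-tetraenedioate | COC(=O)/C(C)=C\CC/C(C)=C/CC/C(C)=C/CC/C(C)=C/C(=O)OC(C)(C)C
F4 | step 8 | tert-butyl (3R,4R,5S,9R,10S)-19-(tert-butyldimethylsilyloxy)-3-hydroxylabda-7,13E-dien-15-oate | O[C@@H]1CC[C@@]2(C)[C@H](CC/C(C)=C/C(=O)OC(C)(C)C)C(C)=CC[C@@H]2[C@]1(C)CO[Si](C)(C)C(C)(C)C
F5 | step 8 | tert-butyl (4R,5S,9R,10S)-19-(tert-butyldimethylsilyloxy)-3-oxolabda-7,13E-dien-15-oate | O=C1CC[C@@]2(C)[C@H](CC/C(C)=C/C(=O)OC(C)(C)C)C(C)=CC[C@@H]2[C@]1(C)CO[Si](C)(C)C(C)(C)C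
F6 | step 8 | tert-butyl (3S,4R,5S,9R,10S)-3-acetoxy-19-(tert-butyldimethylsilyloxy)labda-7,13E-dien-15-oate | CC(=O)O[C@H]1CC[C@@]2(C)[C@H](CC/C(C)=C/C(=O)OC(C)(C)C)C(C)=CC[C@@H]2[C@]1(C)CO[Si](C)(C)C(C)(C)C
F7 | step 8 | tert-butyl (3S,4R,5S,9R,10S)-3-acetoxy-19-hydroxylabda-7,13E-dien-15-oate | CC(=O)O[C@H]1CC[C@@]2(C)[C@H](CC/C(C)=C/C(=O)OC(C)(C)C)C(C)=CC[C@@H]2[C@]1(C)CO
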